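**Retrosynthetic overview**

1. Ring B (pyran: C1, O2, C3, C4, C4a, C8a) closes last. MnO2 oxidation of a bis-allylic diol unveils the C3 ketone and the enal, and the enol oxygen of the resulting vinylogous diketone adds to a C1 aldehyde to give the lactol.
2. The C1 aldehyde comes from a thioester, the C8 ester from acylation of the only secondary ring hydroxyl, and the C8 carbinol from hydroxyl-directed reduction of a C8 ketone.
3. Ring A (carbocycle: C4a, C5, C6, C7, C8, C8a) is disconnected at C6–C7 and C4a–C8a into a 1,3-dioxan-5-one β-keto thioester (C7, C8, C8a and C1) and an alkynal (C4a, C5, C6 with the C4–C3 side chain). The two are joined by conjugate addition then aldol addition in one flask.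
4. Enabling feature: in ring A, C8 lies between two tertiary carbinols, C7 and C8a, whose oxygens are cis-1,3. This is the retron of an acetonide-bridged α,α′-dioxygenated ketone with two nucleophilic α-carbons, while C4a=C5–C6=O is the retron of an ynal with two electrophilic carbons.
5. Ring order: ring A first (step 7, formed as the carbocyclic bridge of a 2,4-dioxabicyclo[3.3.1]nonene), ring B last (step 15).

Key step: step 7

Locants C1 to C8a below are those of the target's isochromene skeleton.
Assumption: the lactol carbon C1 equilibrates and the natural (1R) anomer (C1 OH trans to the C8a OH) is taken as the thermodynamically preferred one; the C3 carbinol of the side-chain fragment and the C6 carbinol of 10 and 11 are temporary stereocentres carried as epimer mixtures, left unspecified in the SMILES and erased by oxidation.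

**Route**

Step 1
Reactants: 1 2,2-dimethyl-1,3-dioxan-5-one
Product: 2 S-methyl 2,2-dimethyl-5-oxo-1,3-dioxane-4-carbothioate
Conditions: LiN(i-Pr)2 (2.1 equiv), THF, −78 °C; MeSC(O)SMe, −78 → −20 °C; AcOH quench
Reagents that add atoms: S,S′-dimethyl dithiocarbonate, CSC(=O)SC
Why: Crossed Claisen-type C-acylation of the ketone lithium enolate by the dithiocarbonate, driven by deprotonation of the β-keto thioester formed; the product is enolized, so no stereocentre of consequence arises.

Step 2
Reactants: 2 S-methyl 2,2-dimethyl-5-oxo-1,3-dioxane-4-carbothioate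
Product: 3 S-methyl 2,2,6-trimethyl-5-oxo-1,3-dioxane-4-carbothioate
Conditions: LiN(i-Pr)2 (2.2 equiv), THF, −78 → 0 °C; MeI (1.05 equiv), −78 °C; AcOH quench
Reagents that add atoms: iodomethane, CI
Why: γ-Alkylation of a β-keto thioester dianion, in which the more basic α′ carbanion is methylated selectively; 3 is used as its diastereomer and enol mixture because both of its stereocentres are erased by enolization in step 7.

Step 3
Reactants: 4 ethyl (E)-4-oxobut-2-enoate
Product: 5 ethyl (E)-4-hydroxyhept-2-en-6-ynoate
Conditions: Zn dust, propargyl bromide, THF, 0 °C → rt; dilute HCl work-up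
Reagents that add atoms: propargyl bromide, C#CCBr
Why: Barbier propargylation, in which the allenylzinc species adds 1,2 to the aldehyde in preference to the enoate and gives the homopropargylic alcohol as a racemate whose carbinol is oxidized away in step 15.

Step 4
Reactants: 5 ethyl (E)-4-hydroxyhept-2-en-6-ynoate
Product: 6 (E)-hept-2-en-6-yne-1,4-diol
Conditions: i-Bu2AlH (3.3 equiv), CH2Cl2, −78 → −20 °C; aq. KNaC4H4O6 (potassium sodium tartrate)
Reagents that add atoms: none
Why: 1,2-Reduction of the enoate to the allylic alcohol by i-Bu2AlH, which leaves the E-alkene and the terminal alkyne untouched at low temperature.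

Step 5
Reactants: 6 (E)-hept-2-en-6-yne-1,4-diol
Product: 7 (E)-1,4-bis(tert-butyldiphenylsilyloxy)hept-2-en-6-yne
Conditions: t-BuPh2SiCl (2.4 equiv), imidazole, DMAP (cat.), DMF, rt → 40 °C
Reagents that add atoms: tert-butylchlorodiphenylsilane, CC(C)(C)[Si](Cl)(c1ccccc1)c1ccccc1
Why: Standard silylation of both hydroxyls with an acid-stable silyl group chosen to survive the acidic acetonide removal in step 8.

Step 6
Reactants: 7 (E)-1,4-bis(tert-butyldiphenylsilyloxy)hept-2-en-6-yne
Product: 8 (E)-5,8-bis(tert-butyldiphenylsilyloxy)oct-6-en-2-ynal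
Conditions: n-BuLi (1.05 equiv), THF, −78 °C; DMF, −78 → 0 °C; inverse quench into aq. KH2PO4
Reagents that add atoms: N,N-dimethylformamide, CN(C)C=O
Why: Formylation of the lithium acetylide with DMF, the buffered inverse quench releasing the ynal without conjugate addition of the liberated amine.

Step 7
Reactants: 3 S-methyl 2,2,6-trimethyl-5-oxo-1,3-dioxane-4-carbothioate; 8 (E)-5,8-bis(tert-butyldiphenylsilyloxy)oct-6-en-2-ynal
Product: 10 acetonide-bridged bicyclic ketol (ring A as a 2,4-dioxabicyclo[3.3.1]non-6-ene), via Z-enal Michael adduct 9 (not isolated)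
Conditions: squaramide catalyst from 9-amino-9-deoxy-epi-quinidine or -quinine and 3,5-bis(trifluoromethyl)aniline (10 mol%, the pseudoenantiomer that furnishes 9), toluene, −40 °C; then DBU (0.5 equiv), −20 → 0 °C
Reagents that add atoms: none
Why: The bifunctional catalyst deprotonates the enolized β-keto thioester 3 and, holding enolate and ynal by hydrogen bonding, directs conjugate addition of the C8a carbon to the alkyne β-carbon (bond C8a–C4a); kinetic anti-protonation of the allenolate puts the formyl group cis to the new quaternary carbon and gives Z-enal 9, whose only enolizable site is C7, so that DBU triggers a 6-(enolendo)-exo-trig aldol addition of the C7 enolate to the aldehyde (bond C7–C6) that closes ring A as the three-carbon bridge of the bicycle. The closest known reaction types are the cinchona-catalysed Michael addition of α-substituted β-keto esters to alkynyl carbonyl compounds and the Michael–aldol α,α′-annulation of cyclic β-keto esters with unsaturated aldehydes to bicyclo[3.3.1]nonanes. The C8a configuration is set by the catalyst (whichever pseudoenantiomer delivers the required sense of induction is used), and the C7 configuration is set by the ring itself, because the new bridge can only span the two cis-diaxial α-positions of the dioxanone, which forces the C7 and C8a oxygens cis; the C7 centre of 3 is erased on enolization and the C6 carbinol is oxidized in step 9. The step needs C- over O-alkylation and 1,4- over 1,2-addition, secured by the soft, doubly stabilized enolate, and a Z-enal, secured by the protonation geometry and, under DBU, by equilibration of any E-isomer through the dienolate while only the Z-isomer is drained by ring closure. Retro-aldol opening is harmless because re-closure can only return the same cis-bridged product.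

Step 8
Reactants: 10 acetonide-bridged bicyclic ketol
Product: 11 ring A ketol triol (C7 OH and C8a OH cis, C8 ketone, C6 carbinol)
Conditions: TsOH·H2O (0.1 equiv), MeOH, 0 °C → rt
Reagents that add atoms: none
Why: Acid-catalysed transketalization to methanol removes the acetonide, which is strained by its 1,3-diaxial bridge and should cleave under conditions that spare the tert-butyldiphenylsilyl ethers, the thioester and the β-hydroxy ketone, with no stereocentre touched.

Step 9
Reactants: 11 ring A ketol triol
Product: 12 ring A enedione diol (C6 and C8 ketones)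
Conditions: MnO2 (activated, excess), CH2Cl2, rt
Reagents that add atoms: none
Why: Chemoselective MnO2 oxidation of the only allylic and only secondary hydroxyl to the C6 enone, the tertiary hydroxyls being inert, which also removes the uncontrolled C6 stereocentre.

Step 10
Reactants: 12 ring A enedione diol
Product: 13 ring A enone triol (C8 OH trans to the C7 and C8a hydroxyls)
Conditions: Me4NBH(OAc)3 (1.5 equiv), MeCN/AcOH (1:1), −35 → −20 °C
Reagents that add atoms: none
Why: Saksena–Evans hydroxyl-directed reduction, in which the two cis tertiary hydroxyls at C7 and C8a exchange onto boron and deliver hydride intramolecularly to the same face of the C8 ketone, so that the new C8 hydroxyl ends anti to both, while the conjugated and less electrophilic C6 carbonyl, which has only one directing hydroxyl, should react more slowly.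

Step 11
Reactants: 14 (R)-3-hydroxybutanoic acid
Product: 16 (R)-3-(tert-butyldimethylsilyloxy)butanoic acid, via bis-silyl ester 15 (not isolated)
Conditions: t-BuMe2SiCl (2.3 equiv), imidazole (4 equiv), DMF, rt; then MeOH/H2O, K2CO3 (0.2 equiv), rt; pH 4 work-up
Reagents that add atoms: tert-butylchlorodimethylsilane, CC(C)(C)[Si](C)(C)Cl
Why: Exhaustive silylation followed by selective solvolysis of the labile silyl ester gives the O-protected acid with the chiral-pool (R) centre untouched.

Step 12
Reactants: 13 ring A enone triol; 16 (R)-3-(tert-butyldimethylsilyloxy)butanoic acid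
Product: 18 C8 (R)-3-(tert-butyldimethylsilyloxy)butanoate of 13, via mixed anhydride 17 (not isolated)
Conditions: 2,4,6-trichlorobenzoyl chloride, Et3N, THF, rt; then 13, DMAP, toluene, rt → 40 °C
Reagents that add atoms: none
Why: Yamaguchi esterification through the mixed anhydride and DMAP acylates the only secondary hydroxyl (C8), the two tertiary hydroxyls being unreactive, and installs the (R)-configured side chain without touching the ring stereocentres.

Step 13
Reactants: 18 C8 (R)-3-(tert-butyldimethylsilyloxy)butanoate of 13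
Product: 19 C1 aldehyde (formyl group on C8a)
Conditions: Pd/C (10 wt%), Et3SiH (3 equiv), acetone, rt
Reagents that add atoms: none
Why: Fukuyama reduction, in which palladium inserts into the C–S bond of the thioester and Et3SiH delivers hydride to give the aldehyde under neutral conditions that should leave the ester, the β,β-disubstituted enone and the hindered trans-alkene untouched.

Step 14
Reactants: 19 C1 aldehyde
Product: 20 desilylated aldehyde pentaol (free C3 carbinol, primary allylic alcohol and side-chain hydroxyl)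
Conditions: HF·pyridine, pyridine, THF, 0 °C → rt
Reagents that add atoms: none
Why: Fluoride-mediated cleavage of all three silyl ethers under buffered, weakly acidic conditions that avoid β-elimination of the hydroxybutanoate and epimerize no centre.

Step 15
Reactants: 20 desilylated aldehyde pentaol
Product: 22 azaphilone D, via seco keto dialdehyde 21 (not isolated)
Conditions: MnO2 (activated, excess), CH2Cl2, rt
Reagents that add atoms: none
Why: MnO2 oxidizes only the two allylic alcohols (primary one to the enal, C3 carbinol to the ketone, the unactivated secondary hydroxyl of the hydroxybutanoate and the tertiary hydroxyls being inert), and the resulting vinylogous 1,3-diketone 21 enolizes towards C4 so that its enol oxygen adds to the C1 aldehyde (6-exo-trig hemiacetalization) to close ring B, the C1 lactol centre being set by anomeric equilibration.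

**Compound list**

1 | 2,2-dimethyl-1,3-dioxan-5-one | CC1(C)OCC(=O)CO1 | starting material
2 | S-methyl 2,2-dimethyl-5-oxo-1,3-dioxane-4-carbothioate | CSC(=O)C1OC(C)(C)OCC1=O | intermediate
3 | S-methyl 2,2,6-trimethyl-5-oxo-1,3-dioxane-4-carbothioate (diastereomer and enol mixture) | CSC(=O)C1OC(C)(C)OC(C)C1=O | intermediate
4 | ethyl (E)-4-oxobut-2-enoate | CCOC(=O)/C=C/C=O | starting material
5 | ethyl (E)-4-hydroxyhept-2-en-6-ynoate (racemic) | CCOC(=O)/C=C/C(O)CC#C | intermediate
6 | (E)-hept-2-en-6-yne-1,4-diol (racemic) | OC/C=C/C(O)CC#C | intermediate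
7 | (E)-1,4-bis(tert-butyldiphenylsilyloxy)hept-2-en-6-yne | C#CCC(O[Si](c1ccccc1)(c1ccccc1)C(C)(C)C)/C=C/CO[Si](c1ccccc1)(c1ccccc1)C(C)(C)C | intermediate
8 | (E)-5,8-bis(tert-butyldiphenylsilyloxy)oct-6-en-2-ynal | O=CC#CCC(O[Si](c1ccccc1)(c1ccccc1)C(C)(C)C)/C=C/CO[Si](c1ccccc1)(c1ccccc1)C(C)(C)C | intermediate
9 | Z-enal Michael adduct: S-methyl 2,2,6-trimethyl-5-oxo-4-[(2Z,6E)-1-oxo-5,8-bis(tert-butyldiphenylsilyloxy)octa-2,6-dien-3-yl]-1,3-dioxane-4-carbothioate, C8a configured as in the target | O=C1C(C)OC(C)(C)O[C@@]1(C(=O)SC)/C(CC(O[Si](c2ccccc2)(c2ccccc2)C(C)(C)C)/C=C/CO[Si](c2ccccc2)(c2ccccc2)C(C)(C)C)=C\C=O | intermediate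
10 | bicyclic ketol: S-methyl 8-hydroxy-1,3,3-trimethyl-9-oxo-6-[(E)-2,5-bis(tert-butyldiphenylsilyloxy)pent-3-enyl]-2,4-dioxabicyclo[3.3.1]non-6-ene-5-carbothioate, both bridgeheads configured as C7 and C8a of the target | O=C1[C@@](C(=O)SC)(OC(C)(C)O2)C(CC(O[Si](c3ccccc3)(c3ccccc3)C(C)(C)C)/C=C/CO[Si](c3ccccc3)(c3ccccc3)C(C)(C)C)=CC(O)[C@]12C | intermediate
11 | ketol triol: S-methyl 1,4,5-trihydroxy-5-methyl-6-oxo-2-[(E)-2,5-bis(tert-butyldiphenylsilyloxy)pent-3-enyl]cyclohex-2-ene-1-carbothioate, 1-OH and 5-OH cis | O=C1[C@@](C(=O)SC)(O)C(CC(O[Si](c2ccccc2)(c2ccccc2)C(C)(C)C)/C=C/CO[Si](c2ccccc2)(c2ccccc2)C(C)(C)C)=CC(O)[C@@]1(C)O | intermediate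
12 | enedione diol: S-methyl 1,5-dihydroxy-5-methyl-4,6-dioxo-2-[(E)-2,5-bis(tert-butyldiphenylsilyloxy)pent-3-enyl]cyclohex-2-ene-1-carbothioate, 1-OH and 5-OH cis | O=C1[C@@](C(=O)SC)(O)C(CC(O[Si](c2ccccc2)(c2ccccc2)C(C)(C)C)/C=C/CO[Si](c2ccccc2)(c2ccccc2)C(C)(C)C)=CC(=O)[C@@]1(C)O | intermediate
13 | enone triol: S-methyl 1,5,6-trihydroxy-5-methyl-4-oxo-2-[(E)-2,5-bis(tert-butyldiphenylsilyloxy)pent-3-enyl]cyclohex-2-ene-1-carbothioate, 1-OH and 5-OH cis, 6-OH trans to both | O[C@@H]1[C@@](C(=O)SC)(O)C(CC(O[Si](c2ccccc2)(c2ccccc2)C(C)(C)C)/C=C/CO[Si](c2ccccc2)(c2ccccc2)C(C)(C)C)=CC(=O)[C@@]1(C)O | intermediate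
14 | (R)-3-hydroxybutanoic acid | C[C@@H](O)CC(=O)O | starting material
15 | tert-butyldimethylsilyl (R)-3-(tert-butyldimethylsilyloxy)butanoate | C[C@@H](O[Si](C)(C)C(C)(C)C)CC(=O)O[Si](C)(C)C(C)(C)C | intermediate
16 | (R)-3-(tert-butyldimethylsilyloxy)butanoic acid | C[C@@H](O[Si](C)(C)C(C)(C)C)CC(=O)O | intermediate
17 | (R)-3-(tert-butyldimethylsilyloxy)butanoic 2,4,6-trichlorobenzoic anhydride | C[C@@H](O[Si](C)(C)C(C)(C)C)CC(=O)OC(=O)c1c(Cl)cc(Cl)cc1Cl | intermediate
18 | 13 esterified at the 6-OH (C8 of the target) with (R)-3-(tert-butyldimethylsilyloxy)butanoic acid | C[C@@H](O[Si](C)(C)C(C)(C)C)CC(=O)O[C@@H]1[C@@](C(=O)SC)(O)C(CC(O[Si](c2ccccc2)(c2ccccc2)C(C)(C)C)/C=C/CO[Si](c2ccccc2)(c2ccccc2)C(C)(C)C)=CC(=O)[C@@]1(C)O | intermediate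
19 | aldehyde: as 18 with the thioester replaced by a formyl group | C[C@@H](O[Si](C)(C)C(C)(C)C)CC(=O)O[C@@H]1[C@@](C=O)(O)C(CC(O[Si](c2ccccc2)(c2ccccc2)C(C)(C)C)/C=C/CO[Si](c2ccccc2)(c2ccccc2)C(C)(C)C)=CC(=O)[C@@]1(C)O | intermediate
20 | desilylated aldehyde: 1-formyl-1,5-dihydroxy-5-methyl-4-oxo-2-[(E)-2,5-dihydroxypent-3-enyl]cyclohex-2-en-6-yl (R)-3-hydroxybutanoate, ring configured as in the target (may exist as a C1/C3 hemiacetal) | C[C@@H](O)CC(=O)O[C@@H]1[C@@](C=O)(O)C(CC(O)/C=C/CO)=CC(=O)[C@@]1(C)O | intermediate
21 | seco keto dialdehyde: as 20 with the side chain oxidized to (E)-2,5-dioxopent-3-enyl | C[C@@H](O)CC(=O)O[C@@H]1[C@@](C=O)(O)C(CC(=O)/C=C/C=O)=CC(=O)[C@@]1(C)O | intermediate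
22 | azaphilone D: (1R,7S,8R,8aS)-1,7,8a-trihydroxy-7-methyl-6-oxo-3-[(E)-3-oxoprop-1-enyl]-6,7,8,8a-tetrahydro-1H-isochromen-8-yl (R)-3-hydroxybutanoate | C[C@@H](O)CC(=O)O[C@@H]1[C@@]2(O)C(=CC(=O)[C@@]1(C)O)C=C(/C=C/C=O)O[C@H]2O | target

**Step count and risks**

Total step count: 15. Longest linear sequence: 12 steps (steps 3–10 and 12–15, from ethyl (E)-4-oxobut-2-enoate).

Steps most likely to fail:

1. Step 7. Risk: poor facial selectivity in the conjugate addition, because the racemic C7 centre of 3 can pair in a mismatched way with the catalyst, so that ring A forms with low enantiomeric purity at C8a. Fallback (sets out from 3 and 8, returns at 18): the cascade is run with Et3N then DBU and no chiral catalyst. This should give the Z-enal as a racemate (9 plus ent-Michael adduct F1) and from it the racemic ketol (10 plus ent-bicyclic ketol F2). The racemate is taken through steps 8, 9 and 10 unchanged, so that 11, 12 and 13 are accompanied by ent-ketol triol F3, ent-enedione F4 and ent-enone triol F5. Esterification with enantiopure 16 under the conditions of step 12 then turns the enantiomers into diastereomers, 18 and ring-A-epimeric ester F6. These are separated by chromatography, and 18 continues with step 13.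

2. Step 12. Risk: failure of acyl transfer to the C8 hydroxyl, which is flanked by two fully substituted carbons, with competing β-elimination of the activated β-silyloxy acid to a crotonyl species. Fallback (sets out from 13, returns at 18): the small, highly reactive electrophile diketene (DMAP cat., CH2Cl2, 0 °C) should acetoacetylate the secondary hydroxyl to give acetoacetate F7. An (R)-selective ketoreductase (NADPH recycled with glucose dehydrogenase and glucose, pH 7 buffer with DMSO) then reduces the side-chain ketone to (R)-3-hydroxybutanoate F8. Silylation of its secondary hydroxyl (t-BuMe2SiCl, imidazole, DMF) gives 18.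

3. Step 10. Risk: over-reduction, through hydride delivery from the C7 hydroxyl to the C6 enone carbonyl in competition with reduction at C8. Fallback (sets out from 11, returns at 13): the order of steps 9 and 10 is reversed. Me4NBH(OAc)3 is applied to 11, where C8 is the only ketone, to give ring A tetraol F9, and MnO2 then oxidizes only the allylic C6 carbinol to give 13. Facial control still rests on the two tertiary hydroxyls, and any C8 epimer arising from delivery by the C6 hydroxyl would be removed at this stage.

**Further compounds**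

F1 | step 7 | ent-Michael adduct (enantiomer of 9 at C8a) | O=C1C(C)OC(C)(C)O[C@]1(C(=O)SC)/C(CC(O[Si](c2ccccc2)(c2ccccc2)C(C)(C)C)/C=C/CO[Si](c2ccccc2)(c2ccccc2)C(C)(C)C)=C\C=O
F2 | step 7 | ent-bicyclic ketol (enantiomer of 10 at both bridgeheads) | O=C1[C@](C(=O)SC)(OC(C)(C)O2)C(CC(O[Si](c3ccccc3)(c3ccccc3)C(C)(C)C)/C=C/CO[Si](c3ccccc3)(c3ccccc3)C(C)(C)C)=CC(O)[C@@]12C
F3 | step 7 | ent-ketol triol (enantiomer of 11 in ring A) | O=C1[C@](C(=O)SC)(O)C(CC(O[Si](c2ccccc2)(c2ccccc2)C(C)(C)C)/C=C/CO[Si](c2ccccc2)(c2ccccc2)C(C)(C)C)=CC(O)[C@]1(C)O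
F4 | step 7 | ent-enedione (enantiomer of 12 in ring A) | O=C1[C@](C(=O)SC)(O)C(CC(O[Si](c2ccccc2)(c2ccccc2)C(C)(C)C)/C=C/CO[Si](c2ccccc2)(c2ccccc2)C(C)(C)C)=CC(=O)[C@]1(C)O
F5 | step 7 | ent-enone triol (enantiomer of 13 in ring A) | O[C@H]1[C@](C(=O)SC)(O)C(CC(O[Si](c2ccccc2)(c2ccccc2)C(C)(C)C)/C=C/CO[Si](c2ccccc2)(c2ccccc2)C(C)(C)C)=CC(=O)[C@]1(C)O
F6 | step 7 | ring-A-epimeric ester (diastereomer of 18 with enantiomeric ring A and (R) side chain) | C[C@@H](O[Si](C)(C)C(C)(C)C)CC(=O)O[C@H]1[C@](C(=O)SC)(O)C(CC(O[Si](c2ccccc2)(c2ccccc2)C(C)(C)C)/C=C/CO[Si](c2ccccc2)(c2ccccc2)C(C)(C)C)=CC(=O)[C@]1(C)O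
F7 | step 12 | acetoacetate of 13 at the C8 hydroxyl | CC(=O)CC(=O)O[C@@H]1[C@@](C(=O)SC)(O)C(CC(O[Si](c2ccccc2)(c2ccccc2)C(C)(C)C)/C=C/CO[Si](c2ccccc2)(c2ccccc2)C(C)(C)C)=CC(=O)[C@@]1(C)O
F8 | step 12 | (R)-3-hydroxybutanoate of 13 at the C8 hydroxyl | C[C@@H](O)CC(=O)O[C@@H]1[C@@](C(=O)SC)(O)C(CC(O[Si](c2ccccc2)(c2ccccc2)C(C)(C)C)/C=C/CO[Si](c2ccccc2)(c2ccccc2)C(C)(C)C)=CC(=O)[C@@]1(C)O
F9 | step 10 | ring A tetraol (11 with the C8 ketone reduced, C8 OH trans to the C7 and C8a hydroxyls) | O[C@@H]1[C@@](C(=O)SC)(O)C(CC(O[Si](c2ccccc2)(c2ccccc2)C(C)(C)C)/C=C/CO[Si](c2ccccc2)(c2ccccc2)C(C)(C)C)=CC(O)[C@@]1(C)O
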